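**Plan**

- Locants C1'–C7' count the oxygenated geranyl chain from the OCH2 on the coumarin oxygen. Retrosynthesis cuts the linoleate ester C–O bond at O6', then the aryl ether bond O–C1', then C2'–C1' and C3'–CH3 of the alkene, then the alkyne carbon C2' from C3', and last the two C7'–CH3 bonds.
- The feature that allows the key step is the acyclic E-alkene C2'=C3', which carries CH3 on C3' and the oxymethylene C1' on C2'. These are the two groups that a syn methylmetalation of a terminal C2'≡C3' alkyne and a one-carbon electrophile deliver. The coumarin bicycle is bought intact, so no ring of the target has to be built.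
- Forward, D-glutamic acid gives the lactone acid; its ester becomes the C7' dimethyl carbinol and its lactone carbon becomes C3' after reduction and alkynylation. The diol is masked as a dioxolane, and methylalumination with formaldehyde capture adds CH3 and C1'.
- The chain is then joined to umbelliferone by Mitsunobu etherification, the diol is released, and the secondary hydroxyl is esterified with linoleic acid.
- Stereochemistry: C6' (R) is C2 of D-glutamic acid, kept through a double inversion in the diazotisation. The E alkene comes from syn carbometalation and retentive trapping. The two Z alkenes arrive with linoleic acid.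

Key step: step 7

**Step 1**
Reactants: 1 D-glutamic acid
Product: 4 (R)-5-oxotetrahydrofuran-2-carboxylic acid, via diazonium carboxylate 2 (not isolated), via alpha-lactone 3 (not isolated)
Conditions: NaNO2, aq. HCl, 0 °C → rt
Reagents that add atoms: none
Why: Diazotisation of an α-amino acid with neighbouring-group participation: the α-carboxylate expels N2 from 2 with inversion to give 3, and the γ-carboxyl opens 3 at the same carbon with a second inversion, so the (R) configuration of 1 is retained in 4.

**Step 2**
Reactants: 4 (R)-5-oxotetrahydrofuran-2-carboxylic acid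
Product: 5 ethyl (R)-5-oxotetrahydrofuran-2-carboxylate
Conditions: EtOH, TsOH·H2O (cat.), toluene, reflux, Dean–Stark
Reagents that add atoms: ethanol, CCO
Why: Fischer esterification driven by azeotropic removal of water; the stereocentre is not involved, and any ring-opened hydroxy diester should relactonise on concentration.

**Step 3**
Reactants: 5 ethyl (R)-5-oxotetrahydrofuran-2-carboxylate
Product: 7 (R)-5-(2-hydroxypropan-2-yl)dihydrofuran-2(3H)-one, via methyl ketone 6 (not isolated)
Conditions: MeMgBr (2.1 equiv), THF, −78 → −40 °C
Reagents that add atoms: methylmagnesium bromide, C[Mg]Br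
Why: Double Grignard addition to an ester; the exocyclic α-alkoxy ester carbonyl is more electrophilic than the lactone carbonyl and ketone 6 is more reactive still, so two equivalents at low temperature should leave the lactone and the stereocentre untouched.

**Step 4**
Reactants: 7 (R)-5-(2-hydroxypropan-2-yl)dihydrofuran-2(3H)-one
Product: 8 (5R)-5-(2-hydroxypropan-2-yl)tetrahydrofuran-2-ol (anomeric mixture)
Conditions: i-Bu2AlH (2.2 equiv), CH2Cl2, −78 °C
Reagents that add atoms: none
Why: Partial reduction of a γ-lactone to the lactol; the first equivalent of hydride is consumed by the tertiary hydroxyl, the aluminium hemiacetal is stable at −78 °C, and the new anomeric centre is of no consequence because it is destroyed in step 5.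

**Step 5**
Reactants: 8 (5R)-5-(2-hydroxypropan-2-yl)tetrahydrofuran-2-ol
Product: 10 (R)-2-methylhept-6-yne-2,3-diol, via open-chain hydroxy aldehyde 9 (not isolated)
Conditions: dimethyl (1-diazo-2-oxopropyl)phosphonate, K2CO3, MeOH, 0 °C → rt
Reagents that add atoms: dimethyl (1-diazo-2-oxopropyl)phosphonate, COP(=O)(OC)C(=[N+]=[N-])C(C)=O
Why: Seyferth–Gilbert homologation in the Ohira–Bestmann form, applied to a lactol that reacts through its aldehyde tautomer 9; the diazophosphonate anion adds, phosphate and N2 are lost, and a 1,2-hydrogen shift gives the terminal alkyne, while the carbinol stereocentre is γ to the aldehyde and cannot epimerise.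

**Step 6**
Reactants: 10 (R)-2-methylhept-6-yne-2,3-diol
Product: 11 (R)-4-(but-3-yn-1-yl)-2,2,5,5-tetramethyl-1,3-dioxolane
Conditions: Me2C(OMe)2, PPTS (cat.), CH2Cl2, rt
Reagents that add atoms: 2,2-dimethoxypropane, COC(C)(C)OC
Why: Acid-catalysed transacetalisation of a vicinal diol to the five-membered dioxolane; no C–O bond of the diol is broken, so the configuration is kept.

**Step 7**
Reactants: 11 (R)-4-(but-3-yn-1-yl)-2,2,5,5-tetramethyl-1,3-dioxolane
Product: 14 (R,E)-3-methyl-5-(2,2,5,5-tetramethyl-1,3-dioxolan-4-yl)pent-2-en-1-ol, via alkenyldimethylalane 12 (not isolated), via lithium alkenylalanate 13 (not isolated)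
Conditions: Me3Al (3 equiv), Cp2ZrCl2 (0.25 equiv), H2O (1.5 equiv), CH2Cl2, −30 °C; volatiles removed in vacuo; n-BuLi (1.2 equiv), hexane/THF, −78 → 0 °C; (CH2O)n (excess), 0 °C → rt; aq. potassium sodium tartrate
Reagents that add atoms: trimethylaluminium, C[Al](C)C; formaldehyde (as paraformaldehyde), C=O
Why: Me3Al and Cp2ZrCl2 form a chloride-bridged methylzirconium–aluminium species that adds methyl and metal to the same face of the C2'≡C3' bond of 11 through a four-centre transition state, placing CH3 on the internal carbon C3' and the metal on the terminal carbon C2'; exchange to aluminium gives the (E)-alkenylalane 12. n-BuLi turns 12 into the more nucleophilic alanate 13, whose alkenyl group attacks monomeric formaldehyde with retention at C2', which forms the C2'–C1' bond and leaves the C4' chain and C1' trans, the E geometry of the target. The closest known reaction type is the Negishi zirconium-catalysed methylalumination of terminal alkynes with hydroxymethylation of the derived alanate, the standard entry to (E)-3-methylalk-2-en-1-ols. No ring closes and no stereocentre is formed; C6' lies three bonds from the reacting carbons and is carried through unchanged. The step needs the metal on the terminal carbon, syn addition, and tolerance of the dioxolane; the first two follow from the unhindered terminal alkyne on an unbranched CH2CH2 tether, and the water-accelerated protocol lets the addition run at −30 °C in a short time, which should keep the Lewis acidic aluminium from opening the acetal.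

**Step 8**
Reactants: 14 (R,E)-3-methyl-5-(2,2,5,5-tetramethyl-1,3-dioxolan-4-yl)pent-2-en-1-ol; 15 umbelliferone
Product: 16 7-{[(R,E)-3-methyl-5-(2,2,5,5-tetramethyl-1,3-dioxolan-4-yl)pent-2-en-1-yl]oxy}-2H-chromen-2-one
Conditions: PPh3, DIAD, THF, 0 °C → rt
Reagents that add atoms: none
Why: Mitsunobu etherification of an acidic phenol with a primary allylic alcohol; direct displacement at C1' should be favoured over allylic transposition, and neither the alkene geometry, the acetal nor C6' is affected.

**Step 9**
Reactants: 16 7-{[(R,E)-3-methyl-5-(2,2,5,5-tetramethyl-1,3-dioxolan-4-yl)pent-2-en-1-yl]oxy}-2H-chromen-2-one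
Product: 17 (R)-marmin, 7-{[(2E,6R)-6,7-dihydroxy-3,7-dimethyloct-2-en-1-yl]oxy}-2H-chromen-2-one
Conditions: AcOH/THF/H2O (3:1:1), 40 °C
Reagents that add atoms: none
Why: Mild acid-catalysed acetal hydrolysis; cleavage occurs at the acetal carbon and not at the C6'–O or C7'–O bonds, so the configuration is kept, and aqueous acetic acid should spare the allyl aryl ether and the coumarin lactone.

**Step 10**
Reactants: 17 (R)-marmin; 18 linoleic acid
Product: 19 (R)-(+)-marmin 6'-linoleate, (3R,6E)-2-hydroxy-2,6-dimethyl-8-[(2-oxo-2H-chromen-7-yl)oxy]oct-6-en-3-yl (9Z,12Z)-octadeca-9,12-dienoate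
Conditions: DCC, DMAP (cat.), CH2Cl2, 0 °C → rt, argon, dark
Reagents that add atoms: none
Why: Steglich esterification; carbodiimide activation and DMAP acyl transfer should acylate the secondary hydroxyl while the tertiary hydroxyl is too hindered to react, and the neutral, oxygen-free conditions leave the skipped (Z,Z)-diene and C6' untouched.

**Compound list**

1 | D-glutamic acid, (R)-2-aminopentanedioic acid | N[C@H](CCC(=O)O)C(=O)O | starting material
2 | (R)-4-carboxy-2-diazoniobutanoate (diazonium carboxylate) | N#[N+][C@H](CCC(=O)O)C(=O)[O-] | intermediate (not isolated)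
3 | (S)-3-(3-oxooxiran-2-yl)propanoic acid (alpha-lactone) | OC(=O)CC[C@@H]1OC1=O | intermediate (not isolated)
4 | (R)-5-oxotetrahydrofuran-2-carboxylic acid | OC(=O)[C@H]1CCC(=O)O1 | intermediate
5 | ethyl (R)-5-oxotetrahydrofuran-2-carboxylate | CCOC(=O)[C@H]1CCC(=O)O1 | intermediate
6 | (R)-5-acetyldihydrofuran-2(3H)-one (methyl ketone) | CC(=O)[C@H]1CCC(=O)O1 | intermediate (not isolated)
7 | (R)-5-(2-hydroxypropan-2-yl)dihydrofuran-2(3H)-one | CC(C)(O)[C@H]1CCC(=O)O1 | intermediate
8 | (5R)-5-(2-hydroxypropan-2-yl)tetrahydrofuran-2-ol, anomeric mixture | CC(C)(O)[C@H]1CCC(O)O1 | intermediate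
9 | (R)-4,5-dihydroxy-5-methylhexanal (open-chain hydroxy aldehyde) | O=CCC[C@@H](O)C(C)(C)O | intermediate (not isolated)
10 | (R)-2-methylhept-6-yne-2,3-diol | C#CCC[C@@H](O)C(C)(C)O | intermediate
11 | (R)-4-(but-3-yn-1-yl)-2,2,5,5-tetramethyl-1,3-dioxolane | CC1(C)O[C@H](CCC#C)C(C)(C)O1 | intermediate
12 | dimethyl[(R,E)-2-methyl-4-(2,2,5,5-tetramethyl-1,3-dioxolan-4-yl)but-1-en-1-yl]alane | CC1(C)O[C@H](CC/C(C)=C/[Al](C)C)C(C)(C)O1 | intermediate (not isolated)
13 | lithium butyl(dimethyl)[(R,E)-2-methyl-4-(2,2,5,5-tetramethyl-1,3-dioxolan-4-yl)but-1-en-1-yl]alanate | CC1(C)O[C@H](CC/C(C)=C/[Al-](C)(C)CCCC)C(C)(C)O1.[Li+] | intermediate (not isolated)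
14 | (R,E)-3-methyl-5-(2,2,5,5-tetramethyl-1,3-dioxolan-4-yl)pent-2-en-1-ol | CC1(C)O[C@H](CC/C(C)=C/CO)C(C)(C)O1 | intermediate
15 | umbelliferone, 7-hydroxy-2H-chromen-2-one | Oc1ccc2ccc(=O)oc2c1 | starting material
16 | 7-{[(R,E)-3-methyl-5-(2,2,5,5-tetramethyl-1,3-dioxolan-4-yl)pent-2-en-1-yl]oxy}-2H-chromen-2-one | CC1(C)O[C@H](CC/C(C)=C/COc2ccc3ccc(=O)oc3c2)C(C)(C)O1 | intermediate
17 | (R)-marmin, 7-{[(2E,6R)-6,7-dihydroxy-3,7-dimethyloct-2-en-1-yl]oxy}-2H-chromen-2-one | CC(C)(O)[C@H](O)CC/C(C)=C/COc1ccc2ccc(=O)oc2c1 | intermediate
18 | linoleic acid, (9Z,12Z)-octadeca-9,12-dienoic acid | CCCCC/C=C\C/C=C\CCCCCCCC(=O)O | starting material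
19 | (R)-(+)-marmin 6'-linoleate | CCCCC/C=C\C/C=C\CCCCCCCC(=O)O[C@H](CC/C(C)=C/COc1ccc2ccc(=O)oc2c1)C(C)(C)O | target

**Step count and risks**

Total step count: 10. Longest linear sequence: 10 steps, from 1 to 19; 15 and 18 are bought and enter in steps 8 and 10.

Steps most likely to fail:

1. Step 7. The Lewis acidic aluminium reagent may open the dioxolane, or the one-carbon capture may be incomplete so that the alkenyl–metal bond is merely protonated on work-up. The fallback makes the same two bonds without trimethylaluminium. It sets out from 11: deprotonation with n-BuLi and addition to paraformaldehyde (THF, −78 °C → rt) would give 5-[(4R)-2,2,5,5-tetramethyl-1,3-dioxolan-4-yl]pent-2-yn-1-ol F1. Hydroxyl-directed trans-hydroalumination with NaAlH2(OCH2CH2OMe)2 (THF, 0 °C) followed by iodine at −78 °C would give (R,Z)-3-iodo-5-(2,2,5,5-tetramethyl-1,3-dioxolan-4-yl)pent-2-en-1-ol F2, with iodine on C3' cis to C1'. Excess Me2CuLi (Et2O, 0 °C) would replace iodine by methyl with retention, and the route is rejoined at 14.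

2. Step 3. The Grignard reagent may also attack the lactone carbonyl, leading to over-addition and ring opening. The fallback separates the two methyl additions. It sets out from 4: (COCl)2 with catalytic DMF in CH2Cl2 would give (R)-5-oxotetrahydrofuran-2-carbonyl chloride F3, and Me2CuLi (Et2O, −78 °C) would convert it into ketone 6, here isolated and used at once because its stereocentre is enolisable. MeTi(OiPr)3 (THF, −30 → 0 °C), which adds to ketones but not to lactones, would then give the carbinol, and the route is rejoined at 7.

3. Step 5. The lactol may release too little free aldehyde, so that base-induced decay of the diazophosphonate outruns the homologation, and the small water-soluble diol may be lost on isolation. The fallback alkynylates a free, protected aldehyde instead. It sets out from 7: LiAlH4 (THF, 0 °C → rt) would give (R)-5-methylhexane-1,4,5-triol F4. Me2C(OMe)2 and PPTS in CH2Cl2 would close the dioxolane on the vicinal diol to give 3-[(4R)-2,2,5,5-tetramethyl-1,3-dioxolan-4-yl]propan-1-ol F5. Dess–Martin periodinane buffered with NaHCO3 (CH2Cl2, rt) would give 3-[(4R)-2,2,5,5-tetramethyl-1,3-dioxolan-4-yl]propanal F6. Ohira–Bestmann alkynylation (K2CO3, MeOH, rt) would then rejoin the route at 11, at the cost of one step more than steps 4 to 6.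

**Further compounds**

F1 | step 7 | 5-[(4R)-2,2,5,5-tetramethyl-1,3-dioxolan-4-yl]pent-2-yn-1-ol | CC1(C)O[C@H](CCC#CCO)C(C)(C)O1
F2 | step 7 | (R,Z)-3-iodo-5-(2,2,5,5-tetramethyl-1,3-dioxolan-4-yl)pent-2-en-1-ol | CC1(C)O[C@H](CC/C(I)=C/CO)C(C)(C)O1
F3 | step 3 | (R)-5-oxotetrahydrofuran-2-carbonyl chloride | O=C(Cl)[C@H]1CCC(=O)O1
F4 | step 5 | (R)-5-methylhexane-1,4,5-triol | CC(C)(O)[C@H](O)CCCO
F5 | step 5 | 3-[(4R)-2,2,5,5-tetramethyl-1,3-dioxolan-4-yl]propan-1-ol | CC1(C)O[C@H](CCCO)C(C)(C)O1
F6 | step 5 | 3-[(4R)-2,2,5,5-tetramethyl-1,3-dioxolan-4-yl]propanal | CC1(C)O[C@H](CCC=O)C(C)(C)O1
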